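## Retrosynthetic overview

1. Target 29 ⇐ 9‑O‑silyl ether 28 ⇐ macrocyclic 8‑epi alcohol 25, by Mitsunobu esterification with inversion at C8.
2. Key disconnection C7–C8: 25 ⇐ seco aldehyde 23. CrCl2 turns the bromomethyl butenolide into an allylchromium in which C7, the β‑carbon of the lactone (normally an acceptor), is the nucleophile (a lactone homoenolate equivalent). It adds to the C8 aldehyde carbon (also normally an acceptor), closing the ten‑membered ring and creating C7, C8 and the α‑methylene lactone in one step.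
3. 23 ⇐ enal 13: C6 by catalytic asymmetric alkenylzinc addition, butenolide by acrylate esterification and ring‑closing metathesis, C8 aldehyde by periodate cleavage of a glyceraldehyde‑derived acetonide.
4. 13 ⇐ neryl acetate (C1–C6, C15, Z‑alkene): ozonolysis, iodo‑Wittig, Nozaki–Hiyama–Kishi coupling with (R)‑glyceraldehyde acetonide (C9), hydroxyl‑directed epoxidation (C1, C10).
5. Ring order: oxirane (step 4), butenolide (step 10), ten‑membered carbocycle last (step 12).

Assumption: germacrane locants are used as atom labels (ring C1–C10; lactone C11, C12, C13; ester carbon C14 on C10; methyl C15 on C4). The CIP labels of C7, C9 and C10 change along the route only because substituent priorities change, not the geometry.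

## Route

Step 1
Reactants: 1 neryl acetate, (2Z)-3,7-dimethylocta-2,6-dien-1-yl acetate
Product: 3 (2Z)-3-methyl-6-oxohex-2-en-1-yl acetate, via secondary ozonide 2 (not isolated)
Conditions: O3 (1.0 equiv), CH2Cl2, −78 °C; then Me2S, −78 → 25 °C
Reagents that add atoms: ozone, [O-][O+]=O
Why: Criegee ozonolysis; the electron‑rich distal trisubstituted alkene reacts faster than the C4=C5 alkene deactivated by the allylic acetate, so one equivalent of ozone cleaves only the prenyl end and leaves the Z‑alkene untouched.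

Step 2
Reactants: 3 (2Z)-3-methyl-6-oxohex-2-en-1-yl acetate; 4 methyl (triphenylphosphoranylidene)acetate
Product: 6 methyl (2Z,6Z)-8-acetoxy-2-iodo-6-methylocta-2,6-dienoate, via iodo ylide 5 (not isolated)
Conditions: 4, NIS, CH2Cl2, −20 °C, 30 min; then 3, −20 → 25 °C
Reagents that add atoms: N-iodosuccinimide, O=C1CCC(=O)N1I
Why: Wittig olefination with the stabilised ylide iodinated in situ (succinimide anion as base) places the ester trans to the chain, giving the (2Z)-α-iodo enoate whose geometry is carried into the epoxide.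

Step 3
Reactants: 6 methyl (2Z,6Z)-8-acetoxy-2-iodo-6-methylocta-2,6-dienoate; 7 (R)-2,2-dimethyl-1,3-dioxolane-4-carbaldehyde
Product: 9 methyl (2E,6Z)-8-acetoxy-2-{(S)-[(4R)-2,2-dimethyl-1,3-dioxolan-4-yl](hydroxy)methyl}-6-methylocta-2,6-dienoate, via alkenylchromium dichloride 8 (not isolated)
Conditions: CrCl2 (4 equiv), NiCl2 (2 mol%), DMF, 25 °C; aqueous work-up
Reagents that add atoms: none
Why: Nozaki–Hiyama–Kishi coupling; the alkenylchromium forms with retention of geometry and adds only to the aldehyde, and Felkin–Anh (anti) addition to the α‑alkoxy aldehyde sets C9 (minor C9 epimer removed by chromatography).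

Step 4
Reactants: 9 methyl (2E,6Z)-8-acetoxy-2-{(S)-[(4R)-2,2-dimethyl-1,3-dioxolan-4-yl](hydroxy)methyl}-6-methylocta-2,6-dienoate
Product: 10 methyl (2S,3R)-3-[(3Z)-5-acetoxy-3-methylpent-3-en-1-yl]-2-{(R)-[(4R)-2,2-dimethyl-1,3-dioxolan-4-yl](hydroxy)methyl}oxirane-2-carboxylate
Conditions: Ti(OiPr)4 (30 mol%), tBuOOH (2 equiv, decane), 4 Å MS, CH2Cl2, −20 → 0 °C
Reagents that add atoms: tert-butyl hydroperoxide, CC(C)(C)OO
Why: hydroxyl‑directed, titanium‑alkoxide‑templated epoxidation (Sharpless type, no tartrate) touches only the alkene bearing a free allylic OH; A(1,3) strain (C2 cis to C9) holds H‑9 in the alkene plane so oxygen is delivered syn to O‑9 (threo), and the concerted transfer keeps C2 cis to C9, setting C10 and C1.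

Step 5
Reactants: 10 methyl (2S,3R)-3-[(3Z)-5-acetoxy-3-methylpent-3-en-1-yl]-2-{(R)-[(4R)-2,2-dimethyl-1,3-dioxolan-4-yl](hydroxy)methyl}oxirane-2-carboxylate
Product: 11 methyl (2R,3R)-3-[(3Z)-5-acetoxy-3-methylpent-3-en-1-yl]-2-{(R)-[(tert-butyldimethylsilyl)oxy][(4R)-2,2-dimethyl-1,3-dioxolan-4-yl]methyl}oxirane-2-carboxylate
Conditions: TBSOTf, 2,6-lutidine, CH2Cl2, −78 → 0 °C
Reagents that add atoms: tert-butyldimethylsilyl triflate, CC(C)(C)[Si](C)(C)OS(=O)(=O)C(F)(F)F
Why: silylation of the hindered secondary alcohol gives a bulky, non‑chelating ether that survives the later periodate, chromium and Mitsunobu steps; no stereocenter is touched.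

Step 6
Reactants: 11 methyl (2R,3R)-3-[(3Z)-5-acetoxy-3-methylpent-3-en-1-yl]-2-{(R)-[(tert-butyldimethylsilyl)oxy][(4R)-2,2-dimethyl-1,3-dioxolan-4-yl]methyl}oxirane-2-carboxylate
Product: 12 methyl (2R,3R)-2-{(R)-[(tert-butyldimethylsilyl)oxy][(4R)-2,2-dimethyl-1,3-dioxolan-4-yl]methyl}-3-[(3Z)-5-hydroxy-3-methylpent-3-en-1-yl]oxirane-2-carboxylate
Conditions: K2CO3 (0.2 equiv), MeOH, 0 °C
Reagents that add atoms: none
Why: base‑catalysed methanolysis (transesterification) removes the allylic acetate, while exchange at the methyl ester is degenerate and the glycidic epoxide is inert to catalytic carbonate at 0 °C.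

Step 7
Reactants: 12 methyl (2R,3R)-2-{(R)-[(tert-butyldimethylsilyl)oxy][(4R)-2,2-dimethyl-1,3-dioxolan-4-yl]methyl}-3-[(3Z)-5-hydroxy-3-methylpent-3-en-1-yl]oxirane-2-carboxylate
Product: 13 methyl (2R,3R)-2-{(R)-[(tert-butyldimethylsilyl)oxy][(4R)-2,2-dimethyl-1,3-dioxolan-4-yl]methyl}-3-[(3Z)-3-methyl-5-oxopent-3-en-1-yl]oxirane-2-carboxylate
Conditions: TEMPO (10 mol%), PhI(OAc)2, CH2Cl2, 25 °C
Reagents that add atoms: none
Why: oxoammonium (TEMPO/PhI(OAc)2) oxidation of the primary allylic alcohol gives the enal under neutral conditions without Z→E isomerisation.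

Step 8
Reactants: 13 methyl (2R,3R)-2-{(R)-[(tert-butyldimethylsilyl)oxy][(4R)-2,2-dimethyl-1,3-dioxolan-4-yl]methyl}-3-[(3Z)-3-methyl-5-oxopent-3-en-1-yl]oxirane-2-carboxylate; 14 hex-1-yne
Product: 17 methyl (2R,3R)-2-{(R)-[(tert-butyldimethylsilyl)oxy][(4R)-2,2-dimethyl-1,3-dioxolan-4-yl]methyl}-3-[(3Z,5S,6E)-5-hydroxy-3-methylundeca-3,6-dien-1-yl]oxirane-2-carboxylate, via hexenylborane 15 (not isolated), via hexenylzinc 16 (not isolated)
Conditions: 14, Cy2BH, toluene, 0 → 25 °C; Et2Zn, −78 °C; (−)-MIB (5 mol%), then 13, −20 → 0 °C; aq. NH4Cl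
Reagents that add atoms: none
Why: hydroboration, boron‑to‑zinc exchange and amino‑alcohol‑catalysed alkenylzinc addition (Oppolzer–Walsh) deliver the alkenyl group to the Si face of the enal, setting C6; esters and the epoxide are inert to organozinc reagents.

Step 9
Reactants: 17 methyl (2R,3R)-2-{(R)-[(tert-butyldimethylsilyl)oxy][(4R)-2,2-dimethyl-1,3-dioxolan-4-yl]methyl}-3-[(3Z,5S,6E)-5-hydroxy-3-methylundeca-3,6-dien-1-yl]oxirane-2-carboxylate; 18 2-(bromomethyl)prop-2-enoic acid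
Product: 20 methyl (2R,3R)-3-[(3Z,5S,6E)-5-{[2-(bromomethyl)prop-2-enoyl]oxy}-3-methylundeca-3,6-dien-1-yl]-2-{(R)-[(tert-butyldimethylsilyl)oxy][(4R)-2,2-dimethyl-1,3-dioxolan-4-yl]methyl}oxirane-2-carboxylate, via O-acylisourea 19 (not isolated)
Conditions: DCC, DMAP (5 mol%), CH2Cl2, −10 → 0 °C
Reagents that add atoms: none
Why: Steglich esterification acylates the C6 alcohol with retention; low temperature and catalytic DMAP spare the allylic bromide.

Step 10
Reactants: 20 methyl (2R,3R)-3-[(3Z,5S,6E)-5-{[2-(bromomethyl)prop-2-enoyl]oxy}-3-methylundeca-3,6-dien-1-yl]-2-{(R)-[(tert-butyldimethylsilyl)oxy][(4R)-2,2-dimethyl-1,3-dioxolan-4-yl]methyl}oxirane-2-carboxylate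
Product: 21 methyl (2R,3R)-3-{(3Z)-4-[(2R)-4-(bromomethyl)-5-oxo-2,5-dihydrofuran-2-yl]-3-methylbut-3-en-1-yl}-2-{(R)-[(tert-butyldimethylsilyl)oxy][(4R)-2,2-dimethyl-1,3-dioxolan-4-yl]methyl}oxirane-2-carboxylate
Conditions: second-generation Grubbs catalyst (10 mol%), toluene (5 mM), 80 °C
Reagents that add atoms: none
Why: ring‑closing metathesis between the disubstituted hexenyl alkene and the acrylate closes the five‑membered butenolide and expels hex‑1‑ene; the trisubstituted Z‑alkene is too hindered to compete and C6 is unaffected.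

Step 11
Reactants: 21 methyl (2R,3R)-3-{(3Z)-4-[(2R)-4-(bromomethyl)-5-oxo-2,5-dihydrofuran-2-yl]-3-methylbut-3-en-1-yl}-2-{(R)-[(tert-butyldimethylsilyl)oxy][(4R)-2,2-dimethyl-1,3-dioxolan-4-yl]methyl}oxirane-2-carboxylate
Product: 23 methyl (2R,3R)-3-{(3Z)-4-[(2R)-4-(bromomethyl)-5-oxo-2,5-dihydrofuran-2-yl]-3-methylbut-3-en-1-yl}-2-{(1S)-1-[(tert-butyldimethylsilyl)oxy]-2-oxoethyl}oxirane-2-carboxylate, via diol 22 (not isolated)
Conditions: H5IO6 (1.5 equiv), EtOAc, 0 → 25 °C; used crude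
Reagents that add atoms: none
Why: periodic acid hydrolyses the terminal acetonide and cleaves the resulting 1,2‑diol in one pot, unmasking the C8 aldehyde under non‑basic conditions that leave the silyl ether, glycidic ester, butenolide and allylic bromide intact.

Step 12
Reactants: 23 methyl (2R,3R)-3-{(3Z)-4-[(2R)-4-(bromomethyl)-5-oxo-2,5-dihydrofuran-2-yl]-3-methylbut-3-en-1-yl}-2-{(1S)-1-[(tert-butyldimethylsilyl)oxy]-2-oxoethyl}oxirane-2-carboxylate
Product: 25 methyl (1R,4Z,6R,7R,8R,9R,10R)-9-[(tert-butyldimethylsilyl)oxy]-1,10-epoxy-8-hydroxygermacra-4,11(13)-dien-12,6-olid-14-oate, via allylchromium dichloride 24 (not isolated)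
Conditions: CrCl2 (10 equiv), THF, 25 °C, 23 added by syringe pump over 12 h (final 2 mM); aq. NH4Cl
Reagents that add atoms: none
Why: intramolecular Nozaki–Hiyama (Barbier‑type) allylation in which C7 of the allylchromium (trivalent chromium), a lactone homoenolate equivalent, attacks the C8 aldehyde through a closed chair transition state with allylic transposition to the exocyclic methylene; attack anti to the C6 side chain gives the trans‑lactone at C7, and the equatorial C9 carbon together with Felkin–Anh approach past the non‑chelating silyloxy group both favour the 8R carbinol.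

Step 13
Reactants: 25 methyl (1R,4Z,6R,7R,8R,9R,10R)-9-[(tert-butyldimethylsilyl)oxy]-1,10-epoxy-8-hydroxygermacra-4,11(13)-dien-12,6-olid-14-oate; 26 (2S)-2-methylbutanoic acid
Product: 28 methyl (1R,4Z,6R,7S,8S,9R,10R)-9-[(tert-butyldimethylsilyl)oxy]-1,10-epoxy-8-{[(2S)-2-methylbutanoyl]oxy}germacra-4,11(13)-dien-12,6-olid-14-oate, via alkoxyphosphonium salt 27 (not isolated)
Conditions: PPh3, DIAD (premixed), toluene, 0 °C; then 25 and 26, 0 → 25 °C
Reagents that add atoms: none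
Why: Mitsunobu esterification; SN2 displacement of the alkoxyphosphonium by the carboxylate inverts C8 to the required 8S configuration and installs the ester without activating, and so without epimerising, the α‑chiral acid.

Step 14
Reactants: 28 methyl (1R,4Z,6R,7S,8S,9R,10R)-9-[(tert-butyldimethylsilyl)oxy]-1,10-epoxy-8-{[(2S)-2-methylbutanoyl]oxy}germacra-4,11(13)-dien-12,6-olid-14-oate
Product: 29 methyl (1R,4Z,6R,7S,8S,9R,10S)-1,10-epoxy-9-hydroxy-8-{[(2S)-2-methylbutanoyl]oxy}germacra-4,11(13)-dien-12,6-olid-14-oate (CNP0581690.1)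
Conditions: HF·pyridine, pyridine, THF, 0 → 25 °C
Reagents that add atoms: none
Why: buffered fluoride desilylation frees O‑9 without the base that would cause acyl migration, Payne rearrangement or conjugate addition to the methylene lactone; no stereocenter is touched.

## Compound list

1 | neryl acetate, (2Z)-3,7-dimethylocta-2,6-dien-1-yl acetate | CC(=O)OC/C=C(/C)CCC=C(C)C | starting material
2 | secondary ozonide, (2Z)-5-(5,5-dimethyl-1,2,4-trioxolan-3-yl)-3-methylpent-2-en-1-yl acetate (not isolated) | CC(=O)OC/C=C(/C)CCC1OOC(C)(C)O1 | intermediate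
3 | (2Z)-3-methyl-6-oxohex-2-en-1-yl acetate | CC(=O)OC/C=C(/C)CCC=O | intermediate
4 | methyl (triphenylphosphoranylidene)acetate | COC(=O)C=P(c1ccccc1)(c1ccccc1)c1ccccc1 | starting material
5 | iodo ylide, methyl iodo(triphenylphosphoranylidene)acetate (not isolated) | COC(=O)C(I)=P(c1ccccc1)(c1ccccc1)c1ccccc1 | intermediate
6 | methyl (2Z,6Z)-8-acetoxy-2-iodo-6-methylocta-2,6-dienoate | COC(=O)/C(I)=C/CC/C(C)=C\COC(C)=O | intermediate
7 | (R)-2,2-dimethyl-1,3-dioxolane-4-carbaldehyde, (R)-glyceraldehyde acetonide | O=C[C@H]1COC(C)(C)O1 | starting material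
8 | alkenylchromium dichloride, [(1Z,5Z)-7-acetoxy-1-(methoxycarbonyl)-5-methylhepta-1,5-dien-1-yl]chromium dichloride (not isolated) | COC(=O)/C(=C/CC/C(C)=C\COC(C)=O)[Cr](Cl)Cl | intermediate
9 | methyl (2E,6Z)-8-acetoxy-2-{(S)-[(4R)-2,2-dimethyl-1,3-dioxolan-4-yl](hydroxy)methyl}-6-methylocta-2,6-dienoate | COC(=O)/C(=C/CC/C(C)=C\COC(C)=O)[C@H](O)[C@H]1COC(C)(C)O1 | intermediate
10 | methyl (2S,3R)-3-[(3Z)-5-acetoxy-3-methylpent-3-en-1-yl]-2-{(R)-[(4R)-2,2-dimethyl-1,3-dioxolan-4-yl](hydroxy)methyl}oxirane-2-carboxylate | CC(=O)OC/C=C(/C)CC[C@H]1O[C@@]1(C(=O)OC)[C@H](O)[C@H]2COC(C)(C)O2 | intermediate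
11 | methyl (2R,3R)-3-[(3Z)-5-acetoxy-3-methylpent-3-en-1-yl]-2-{(R)-[(tert-butyldimethylsilyl)oxy][(4R)-2,2-dimethyl-1,3-dioxolan-4-yl]methyl}oxirane-2-carboxylate | CC(=O)OC/C=C(/C)CC[C@H]1O[C@@]1(C(=O)OC)[C@H](O[Si](C)(C)C(C)(C)C)[C@H]2COC(C)(C)O2 | intermediate
12 | methyl (2R,3R)-2-{(R)-[(tert-butyldimethylsilyl)oxy][(4R)-2,2-dimethyl-1,3-dioxolan-4-yl]methyl}-3-[(3Z)-5-hydroxy-3-methylpent-3-en-1-yl]oxirane-2-carboxylate | OC/C=C(/C)CC[C@H]1O[C@@]1(C(=O)OC)[C@H](O[Si](C)(C)C(C)(C)C)[C@H]2COC(C)(C)O2 | intermediate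
13 | methyl (2R,3R)-2-{(R)-[(tert-butyldimethylsilyl)oxy][(4R)-2,2-dimethyl-1,3-dioxolan-4-yl]methyl}-3-[(3Z)-3-methyl-5-oxopent-3-en-1-yl]oxirane-2-carboxylate | O=C/C=C(/C)CC[C@H]1O[C@@]1(C(=O)OC)[C@H](O[Si](C)(C)C(C)(C)C)[C@H]2COC(C)(C)O2 | intermediate
14 | hex-1-yne | CCCCC#C | starting material
15 | hexenylborane, dicyclohexyl[(1E)-hex-1-en-1-yl]borane (not isolated) | CCCC/C=C/B(C1CCCCC1)C1CCCCC1 | intermediate
16 | hexenylzinc, ethyl[(1E)-hex-1-en-1-yl]zinc (not isolated) | CCCC/C=C/[Zn]CC | intermediate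
17 | methyl (2R,3R)-2-{(R)-[(tert-butyldimethylsilyl)oxy][(4R)-2,2-dimethyl-1,3-dioxolan-4-yl]methyl}-3-[(3Z,5S,6E)-5-hydroxy-3-methylundeca-3,6-dien-1-yl]oxirane-2-carboxylate | CCCC/C=C/[C@H](O)/C=C(/C)CC[C@H]1O[C@@]1(C(=O)OC)[C@H](O[Si](C)(C)C(C)(C)C)[C@H]2COC(C)(C)O2 | intermediate
18 | 2-(bromomethyl)prop-2-enoic acid | OC(=O)C(=C)CBr | starting material
19 | O-acylisourea from 18 and DCC (not isolated) | C=C(CBr)C(=O)OC(=NC1CCCCC1)NC1CCCCC1 | intermediate
20 | methyl (2R,3R)-3-[(3Z,5S,6E)-5-{[2-(bromomethyl)prop-2-enoyl]oxy}-3-methylundeca-3,6-dien-1-yl]-2-{(R)-[(tert-butyldimethylsilyl)oxy][(4R)-2,2-dimethyl-1,3-dioxolan-4-yl]methyl}oxirane-2-carboxylate | CCCC/C=C/[C@H](OC(=O)C(=C)CBr)/C=C(/C)CC[C@H]1O[C@@]1(C(=O)OC)[C@H](O[Si](C)(C)C(C)(C)C)[C@H]2COC(C)(C)O2 | intermediate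
21 | methyl (2R,3R)-3-{(3Z)-4-[(2R)-4-(bromomethyl)-5-oxo-2,5-dihydrofuran-2-yl]-3-methylbut-3-en-1-yl}-2-{(R)-[(tert-butyldimethylsilyl)oxy][(4R)-2,2-dimethyl-1,3-dioxolan-4-yl]methyl}oxirane-2-carboxylate | BrCC1=C[C@@H](/C=C(/C)CC[C@H]2O[C@@]2(C(=O)OC)[C@H](O[Si](C)(C)C(C)(C)C)[C@H]3COC(C)(C)O3)OC1=O | intermediate
22 | diol, methyl (2R,3R)-3-{(3Z)-4-[(2R)-4-(bromomethyl)-5-oxo-2,5-dihydrofuran-2-yl]-3-methylbut-3-en-1-yl}-2-{(1R,2R)-1-[(tert-butyldimethylsilyl)oxy]-2,3-dihydroxypropyl}oxirane-2-carboxylate (not isolated) | BrCC1=C[C@@H](/C=C(/C)CC[C@H]2O[C@@]2(C(=O)OC)[C@H](O[Si](C)(C)C(C)(C)C)[C@H](O)CO)OC1=O | intermediate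
23 | methyl (2R,3R)-3-{(3Z)-4-[(2R)-4-(bromomethyl)-5-oxo-2,5-dihydrofuran-2-yl]-3-methylbut-3-en-1-yl}-2-{(1S)-1-[(tert-butyldimethylsilyl)oxy]-2-oxoethyl}oxirane-2-carboxylate | BrCC1=C[C@@H](/C=C(/C)CC[C@H]2O[C@@]2(C(=O)OC)[C@H](O[Si](C)(C)C(C)(C)C)C=O)OC1=O | intermediate
24 | allylchromium dichloride of 23, CrCl2 on C13 in place of bromine (not isolated) | Cl[Cr](Cl)CC1=C[C@@H](/C=C(/C)CC[C@H]2O[C@@]2(C(=O)OC)[C@H](O[Si](C)(C)C(C)(C)C)C=O)OC1=O | intermediate
25 | methyl (1R,4Z,6R,7R,8R,9R,10R)-9-[(tert-butyldimethylsilyl)oxy]-1,10-epoxy-8-hydroxygermacra-4,11(13)-dien-12,6-olid-14-oate (8-epi series) | C=C1C(=O)O[C@@H]2/C=C(/C)CC[C@H]3O[C@@]3(C(=O)OC)[C@H](O[Si](C)(C)C(C)(C)C)[C@H](O)[C@@H]12 | intermediate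
26 | (2S)-2-methylbutanoic acid | CC[C@H](C)C(=O)O | starting material
27 | alkoxyphosphonium salt, 8-O-triphenylphosphonio derivative of 25 as its (2S)-2-methylbutanoate (not isolated) | C=C1C(=O)O[C@@H]2/C=C(/C)CC[C@H]3O[C@@]3(C(=O)OC)[C@H](O[Si](C)(C)C(C)(C)C)[C@H](O[P+](c4ccccc4)(c4ccccc4)c4ccccc4)[C@@H]12.CC[C@H](C)C(=O)[O-] | intermediate
28 | methyl (1R,4Z,6R,7S,8S,9R,10R)-9-[(tert-butyldimethylsilyl)oxy]-1,10-epoxy-8-{[(2S)-2-methylbutanoyl]oxy}germacra-4,11(13)-dien-12,6-olid-14-oate | C=C1C(=O)O[C@@H]2/C=C(/C)CC[C@H]3O[C@@]3(C(=O)OC)[C@H](O[Si](C)(C)C(C)(C)C)[C@@H](OC(=O)[C@@H](C)CC)[C@@H]12 | intermediate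
29 | methyl (1R,4Z,6R,7S,8S,9R,10S)-1,10-epoxy-9-hydroxy-8-{[(2S)-2-methylbutanoyl]oxy}germacra-4,11(13)-dien-12,6-olid-14-oate (CNP0581690.1) | C=C1C(=O)O[C@@H]2/C=C(/C)CC[C@H]3O[C@@]3(C(=O)OC)[C@H](O)[C@@H](OC(=O)[C@@H](C)CC)[C@@H]12 | target

## Step count and risk

Total steps: 14. Longest linear sequence: 14 steps, from neryl acetate 1 to 29; all other partners (4, 7, 14, 18, 26) are bought.

The three steps most likely to fail:

Step 12 (ring closure). A ten‑membered ring is closed while two stereocenters are set, so oligomerisation or the wrong face at C7 or C8 are real risks. Fallback: generate the nucleophile by catalytic polarity reversal of an allyl acetate instead of by stoichiometric reduction of the bromide. Setting out from 21, KOAc (DMF, 0 °C) gives the acetoxymethyl butenolide acetonide F1. H5IO6 (EtOAc) then gives, through the acetoxymethyl butenolide diol F2 (not isolated), the acetoxymethyl butenolide aldehyde F3. Pd(PPh3)4 (5 mol%) and InI (THF, 25 °C, 2 mM) ionise the acetate with zerovalent palladium, and monovalent indium reduces the resulting allylpalladium to the allylindium acetate iodide F4 (trivalent indium, not isolated). This adds to the aldehyde through the same closed transition state and comes back to the route at 25.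

Step 13 (Mitsunobu at C8). The carbinol is flanked by two branched carbons in a medium ring, so elimination or no reaction may win over SN2. Fallback: invert C8 by oxidation and reduction and then acylate with retention. Setting out from 25, Dess–Martin periodinane (NaHCO3, CH2Cl2, 0 °C) gives the C8 ketone F5. NaBH4 with CeCl3·7H2O (MeOH, −78 °C) reduces it by Felkin–Anh attack anti to the non‑chelating silyloxy group; because hydride is now the incoming group this gives the 8S alcohol F6. Steglich esterification with 26 (DCC, DMAP, through the methylbutanoyl isourea F7, not isolated) comes back to the route at 28.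

Step 4 (directed epoxidation). The alkene is conjugated to an ester, so the titanium‑bound peroxide may react slowly or with low threo selectivity. Fallback: reverse the electronic demand and use a nucleophilic Weitz–Scheffer epoxidation. Setting out from 9, tBuOOLi (THF, −20 °C) adds in conjugate fashion, with the lithium alkoxide of O‑9 delivering the peroxide to the syn face before ring closure, and comes back to the route at 10. The epoxide geometry is then set in the ring‑closure step and must be checked. New compounds on this path: none F0.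

## Further compounds

F1 | step 12 | acetoxymethyl butenolide acetonide (21 with acetate in place of bromide) | CC(=O)OCC1=C[C@@H](/C=C(/C)CC[C@H]2O[C@@]2(C(=O)OC)[C@H](O[Si](C)(C)C(C)(C)C)[C@H]3COC(C)(C)O3)OC1=O
F2 | step 12 | acetoxymethyl butenolide diol (not isolated) | CC(=O)OCC1=C[C@@H](/C=C(/C)CC[C@H]2O[C@@]2(C(=O)OC)[C@H](O[Si](C)(C)C(C)(C)C)[C@H](O)CO)OC1=O
F3 | step 12 | acetoxymethyl butenolide aldehyde | CC(=O)OCC1=C[C@@H](/C=C(/C)CC[C@H]2O[C@@]2(C(=O)OC)[C@H](O[Si](C)(C)C(C)(C)C)C=O)OC1=O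
F4 | step 12 | allylindium acetate iodide (not isolated) | CC(=O)O[In](I)CC1=C[C@@H](/C=C(/C)CC[C@H]2O[C@@]2(C(=O)OC)[C@H](O[Si](C)(C)C(C)(C)C)C=O)OC1=O
F5 | step 13 | C8 ketone | C=C1C(=O)O[C@@H]2/C=C(/C)CC[C@H]3O[C@@]3(C(=O)OC)[C@H](O[Si](C)(C)C(C)(C)C)C(=O)[C@@H]12
F6 | step 13 | 8S alcohol | C=C1C(=O)O[C@@H]2/C=C(/C)CC[C@H]3O[C@@]3(C(=O)OC)[C@H](O[Si](C)(C)C(C)(C)C)[C@@H](O)[C@@H]12
F7 | step 13 | methylbutanoyl isourea (not isolated) | CC[C@H](C)C(=O)OC(=NC1CCCCC1)NC1CCCCC1
F0 | step 4 | none | none
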